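**Strategy**

The route rests on disconnecting the C2–C3 bond of ring C. The precursor is an acyclic α-diazoketone in which the future C3 is the diazo carbon beside the C4 carbonyl and the future C2 is the methylene of an aryl benzyl ether linking ring A to ring B. A chiral dirhodium carboxylate turns the diazo carbon into a carbene that inserts into one enantiotopic C–H bond of this methylene, which is activated by the ether oxygen O1 and by the para-methoxy group of ring B. One operation thus closes the pyranone ring, forms C2–C3 and sets the C2 stereocentre. Silyl ethers mask the three phenols.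

Key step: step 9

Abbreviations: TBS = tert-butyldimethylsilyl; prenyl = 3-methylbut-2-en-1-yl; Rh2(PTTL)4 = dirhodium tetrakis[N-phthaloyl-tert-leucinate], a divalent rhodium carboxylate.

Assumption: Rh2(PTTL)4 is used as the enantiomer that delivers the (S)-configured C2; a model insertion settles the choice.

**Route**

Step 1
Reactants: 1 2-bromo-3-hydroxy-4-methoxybenzaldehyde; 2 tributyl(3-methylbut-2-en-1-yl)stannane
Product: 3 3-hydroxy-4-methoxy-2-(3-methylbut-2-en-1-yl)benzaldehyde
Conditions: Pd(PPh3)4 (5 mol %), DMF, 100 °C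
Reagents that add atoms: none
Why: Stille cross-coupling, in which zerovalent palladium inserts into the C–Br bond activated by the ortho formyl group and the prenyl group, delivered by the allylstannane, is expected to eliminate reductively from its less hindered primary terminus to give the linear prenyl arene; the free phenol is tolerated and no stereocentre is formed.

Step 2
Reactants: 3 3-hydroxy-4-methoxy-2-(3-methylbut-2-en-1-yl)benzaldehyde
Product: 4 3-(tert-butyldimethylsilyloxy)-4-methoxy-2-(3-methylbut-2-en-1-yl)benzaldehyde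
Conditions: TBSCl, imidazole, DMF, rt
Reagents that add atoms: tert-butyldimethylsilyl chloride, CC(C)(C)[Si](C)(C)Cl
Why: Imidazole-promoted silyl ether formation masks the only acidic group of ring B, so that it can neither compete in the later Mitsunobu etherification nor intercept the carbene.

Step 3
Reactants: 4 3-(tert-butyldimethylsilyloxy)-4-methoxy-2-(3-methylbut-2-en-1-yl)benzaldehyde
Product: 5 [3-(tert-butyldimethylsilyloxy)-4-methoxy-2-(3-methylbut-2-en-1-yl)phenyl]methanol
Conditions: NaBH4, MeOH–THF, 0 °C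
Reagents that add atoms: none
Why: Borohydride reduction of the aryl aldehyde gives the benzylic alcohol, and the aryl silyl ether and the trisubstituted alkene are inert to NaBH4 at 0 °C.

Step 4
Reactants: 6 1-(2,4,6-trihydroxyphenyl)ethan-1-one; 7 1-bromo-3-methylbut-2-ene
Product: 8 1-[2,4,6-trihydroxy-3-(3-methylbut-2-en-1-yl)phenyl]ethan-1-one
Conditions: DBU, THF, 0 °C to rt, 7 in slight deficit
Reagents that add atoms: none
Why: Direct C-prenylation of the ambident phloroglucinol-type phenoxide (Friedel–Crafts-type nuclear alkylation) should occur at one of the two equivalent ring CH positions, and the deficit of bromide limits bis-prenylation and O-prenylation, whose products are removed by chromatography.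

Step 5
Reactants: 8 1-[2,4,6-trihydroxy-3-(3-methylbut-2-en-1-yl)phenyl]ethan-1-one
Product: 9 1-[4-(tert-butyldimethylsilyloxy)-2,6-dihydroxy-3-(3-methylbut-2-en-1-yl)phenyl]ethan-1-one
Conditions: TBSCl (1.05 equiv), imidazole, CH2Cl2–DMF, 0 °C
Reagents that add atoms: tert-butyldimethylsilyl chloride, CC(C)(C)[Si](C)(C)Cl
Why: Selective silyl ether formation is expected at the 4-hydroxyl, which is para to the acetyl group, the most acidic and the only one that cannot chelate the carbonyl.

Step 6
Reactants: 9 1-[4-(tert-butyldimethylsilyloxy)-2,6-dihydroxy-3-(3-methylbut-2-en-1-yl)phenyl]ethan-1-one; 5 [3-(tert-butyldimethylsilyloxy)-4-methoxy-2-(3-methylbut-2-en-1-yl)phenyl]methanol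
Product: 10 1-[6-{[3-(TBS-oxy)-4-methoxy-2-prenylphenyl]methoxy}-4-(TBS-oxy)-2-hydroxy-3-prenylphenyl]ethan-1-one
Conditions: PPh3, DIAD, THF, 0 °C to rt
Reagents that add atoms: none
Why: Mitsunobu etherification, in which the alkoxyphosphonium ion of the benzylic alcohol should be displaced by the less hindered ortho phenol (flanked by a ring hydrogen), while the hydroxyl beside the prenyl group is shielded and stays chelated to the carbonyl, which also disfavours bis-etherification.

Step 7
Reactants: 10 1-[6-{[3-(TBS-oxy)-4-methoxy-2-prenylphenyl]methoxy}-4-(TBS-oxy)-2-hydroxy-3-prenylphenyl]ethan-1-one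
Product: 11 1-[6-{[3-(TBS-oxy)-4-methoxy-2-prenylphenyl]methoxy}-2,4-bis(TBS-oxy)-3-prenylphenyl]ethan-1-one
Conditions: TBSOTf, 2,6-lutidine, CH2Cl2, −78 to 0 °C
Reagents that add atoms: tert-butyldimethylsilyl trifluoromethanesulfonate, CC(C)(C)[Si](C)(C)OS(=O)(=O)C(F)(F)F
Why: Silyl ether formation with the reactive silyl triflate caps the remaining hindered, chelated phenol with a group that has no C–H bond alpha to oxygen, so that this ortho oxygen stays silent in the carbene step.

Step 8
Reactants: 11 1-[6-{[3-(TBS-oxy)-4-methoxy-2-prenylphenyl]methoxy}-2,4-bis(TBS-oxy)-3-prenylphenyl]ethan-1-one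
Product: 13 2-diazo-1-[6-{[3-(TBS-oxy)-4-methoxy-2-prenylphenyl]methoxy}-2,4-bis(TBS-oxy)-3-prenylphenyl]ethan-1-one, via trifluoroacetyl diketone 12 (not isolated)
Conditions: LiN(SiMe3)2, THF, −78 °C; CF3CO2CH2CF3, −78 °C; then MsN3, Et3N, H2O, MeCN, rt
Reagents that add atoms: methanesulfonyl azide, CS(=O)(=O)N=[N+]=[N-] (the two diazo nitrogens); 2,2,2-trifluoroethyl trifluoroacetate, O=C(OCC(F)(F)F)C(F)(F)F (trifluoroacetyl group of 12 only, lost again on diazo transfer)
Why: Danheiser detrifluoroacetylative diazo transfer, in which Claisen trifluoroacetylation of the kinetically deprotonated methyl ketone gives the activated 1,3-diketone 12, to which the sulfonyl azide transfers N2 under mild amine base with loss of the trifluoroacetyl group as the N-acylsulfonamide, conditions that aryl silyl ethers, the benzylic ether and the prenyl groups should tolerate.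

Step 9
Reactants: 13 2-diazo-1-[6-{[3-(TBS-oxy)-4-methoxy-2-prenylphenyl]methoxy}-2,4-bis(TBS-oxy)-3-prenylphenyl]ethan-1-one
Product: 14 (2S)-5,7-bis(TBS-oxy)-2-[3-(TBS-oxy)-4-methoxy-2-prenylphenyl]-6-prenyl-2,3-dihydro-4H-chromen-4-one
Conditions: Rh2(PTTL)4 (1 mol %, enantiomer chosen to give 14), CH2Cl2, 4 Å molecular sieves, slow addition of 13, 0 °C to rt
Reagents that add atoms: none
Why: The dirhodium catalyst should decompose the diazoketone with loss of N2 to an electrophilic rhodium-bound acylcarbene, which inserts into a C–H bond of the ArO–CH2–Ar methylene through a three-centre, hydride-transfer-like transition state and thereby forms the C2–C3 bond directly. The closest known reaction type is the intramolecular C–H insertion of ortho-alkoxyaryl α-diazoketones to chroman-4-ones under catalysis by chiral divalent rhodium carboxylates. Ring C closes as a 1,6-insertion, because the atom in the usual 1,5-position is the ether oxygen O1, whose lone pair activates the adjacent C–H bond, further assisted here by the para-methoxy group of ring B. The new stereocentre C2 is under catalyst control, the chiral carboxylate pocket distinguishing the two enantiotopic benzylic hydrogens. The step needs site selectivity over oxonium-ylide formation at the ether oxygens, which is countered by the weak donor ability of these ring-conjugated aryl ether oxygens and by the absence of any C–H bond alpha to the silylated oxygen on the other flank. Alkene cyclopropanation is excluded by geometry, since the ring A prenyl group is meta to the acyl carbon and the ring B prenyl group could be reached only through a ring of nine or more atoms, while slow addition suppresses carbene dimerisation.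

Step 10
Reactants: 14 (2S)-5,7-bis(TBS-oxy)-2-[3-(TBS-oxy)-4-methoxy-2-prenylphenyl]-6-prenyl-2,3-dihydro-4H-chromen-4-one
Product: 15 (2S)-5,7-dihydroxy-2-[3-hydroxy-4-methoxy-2-(3-methylbut-2-en-1-yl)phenyl]-6-(3-methylbut-2-en-1-yl)-2,3-dihydro-4H-chromen-4-one (CNP0306216.1)
Conditions: Bu4NF, AcOH (1:1), THF, 0 °C
Reagents that add atoms: none
Why: Fluoride-mediated cleavage of the three aryl silyl ethers, buffered with acetic acid so that no free phenoxide can open ring C by retro-oxa-Michael reaction, should leave C2 configurationally intact and the prenyl groups and the methyl ether untouched.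

**Compound list**

1 | 2-bromo-3-hydroxy-4-methoxybenzaldehyde | COc1ccc(C=O)c(Br)c1O | starting material
2 | tributyl(3-methylbut-2-en-1-yl)stannane | CCCC[Sn](CCCC)(CCCC)CC=C(C)C | starting material
3 | 3-hydroxy-4-methoxy-2-(3-methylbut-2-en-1-yl)benzaldehyde | COc1ccc(C=O)c(CC=C(C)C)c1O | intermediate
4 | 3-(tert-butyldimethylsilyloxy)-4-methoxy-2-(3-methylbut-2-en-1-yl)benzaldehyde | COc1ccc(C=O)c(CC=C(C)C)c1O[Si](C)(C)C(C)(C)C | intermediate
5 | [3-(tert-butyldimethylsilyloxy)-4-methoxy-2-(3-methylbut-2-en-1-yl)phenyl]methanol | COc1ccc(CO)c(CC=C(C)C)c1O[Si](C)(C)C(C)(C)C | intermediate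
6 | 1-(2,4,6-trihydroxyphenyl)ethan-1-one | CC(=O)c1c(O)cc(O)cc1O | starting material
7 | 1-bromo-3-methylbut-2-ene (prenyl bromide) | CC(C)=CCBr | starting material
8 | 1-[2,4,6-trihydroxy-3-(3-methylbut-2-en-1-yl)phenyl]ethan-1-one | CC(=O)c1c(O)cc(O)c(CC=C(C)C)c1O | intermediate
9 | 1-[4-(tert-butyldimethylsilyloxy)-2,6-dihydroxy-3-(3-methylbut-2-en-1-yl)phenyl]ethan-1-one | CC(=O)c1c(O)cc(O[Si](C)(C)C(C)(C)C)c(CC=C(C)C)c1O | intermediate
10 | 1-[6-{[3-(TBS-oxy)-4-methoxy-2-prenylphenyl]methoxy}-4-(TBS-oxy)-2-hydroxy-3-prenylphenyl]ethan-1-one | CC(=O)c1c(OCc2ccc(OC)c(O[Si](C)(C)C(C)(C)C)c2CC=C(C)C)cc(O[Si](C)(C)C(C)(C)C)c(CC=C(C)C)c1O | intermediate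
11 | 1-[6-{[3-(TBS-oxy)-4-methoxy-2-prenylphenyl]methoxy}-2,4-bis(TBS-oxy)-3-prenylphenyl]ethan-1-one | CC(=O)c1c(OCc2ccc(OC)c(O[Si](C)(C)C(C)(C)C)c2CC=C(C)C)cc(O[Si](C)(C)C(C)(C)C)c(CC=C(C)C)c1O[Si](C)(C)C(C)(C)C | intermediate
12 | 4,4,4-trifluoro-1-[6-{[3-(TBS-oxy)-4-methoxy-2-prenylphenyl]methoxy}-2,4-bis(TBS-oxy)-3-prenylphenyl]butane-1,3-dione | O=C(CC(=O)c1c(OCc2ccc(OC)c(O[Si](C)(C)C(C)(C)C)c2CC=C(C)C)cc(O[Si](C)(C)C(C)(C)C)c(CC=C(C)C)c1O[Si](C)(C)C(C)(C)C)C(F)(F)F | intermediate
13 | 2-diazo-1-[6-{[3-(TBS-oxy)-4-methoxy-2-prenylphenyl]methoxy}-2,4-bis(TBS-oxy)-3-prenylphenyl]ethan-1-one | [N-]=[N+]=CC(=O)c1c(OCc2ccc(OC)c(O[Si](C)(C)C(C)(C)C)c2CC=C(C)C)cc(O[Si](C)(C)C(C)(C)C)c(CC=C(C)C)c1O[Si](C)(C)C(C)(C)C | intermediate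
14 | (2S)-5,7-bis(TBS-oxy)-2-[3-(TBS-oxy)-4-methoxy-2-prenylphenyl]-6-prenyl-2,3-dihydro-4H-chromen-4-one | COc1ccc([C@@H]2CC(=O)c3c(cc(O[Si](C)(C)C(C)(C)C)c(CC=C(C)C)c3O[Si](C)(C)C(C)(C)C)O2)c(CC=C(C)C)c1O[Si](C)(C)C(C)(C)C | intermediate
15 | (2S)-5,7-dihydroxy-2-[3-hydroxy-4-methoxy-2-(3-methylbut-2-en-1-yl)phenyl]-6-(3-methylbut-2-en-1-yl)-2,3-dihydro-4H-chromen-4-one (CNP0306216.1) | COc1ccc([C@@H]2CC(=O)c3c(cc(O)c(CC=C(C)C)c3O)O2)c(CC=C(C)C)c1O | target

**Step count and risks**

Total step count: 10. Longest linear sequence: 8 steps (steps 1, 2, 3, 6, 7, 8, 9, 10, from compound 1).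

Most likely to fail, first: step 9. The carbene may be captured by the lone pair of the benzylic ether oxygen, followed by a 1,2-shift of the electron-rich benzyl group and ring contraction, or the two enantiotopic hydrogens may be discriminated poorly. The fallback changes the bond-forming principle from carbene insertion to oxidative C–H cleavage. It sets out from 11, which is deprotonated with KN(SiMe3)2 in THF at −78 °C and O-acetylated with Ac2O to the enol acetate F1. Treatment with DDQ, 2,6-dichloropyridine, LiClO4 and 4 Å molecular sieves in 1,2-dichloroethane should abstract hydride from the para-methoxybenzylic ether carbon. The resulting aryloxocarbenium ion is captured by the tethered enol acetate in a six-membered Mukaiyama-type closure of the same C2–C3 bond, giving the racemic silyl-protected flavanone F2. Preparative HPLC on a chiral stationary phase separates F2 into the (R)-enantiomer F3, which is discarded, and the (S)-enantiomer, at which point the fallback comes back to the route at 14.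

Second: step 8. The ortho silyl group may migrate from the phenolic oxygen to the enolate oxygen during deprotonation, or the para silyl ether may be lost hydrolytically in the aqueous amine medium. The fallback avoids any enolate. It sets out from 11, which is condensed with tert-butoxybis(dimethylamino)methane (Bredereck's reagent) in toluene at 60 °C to the (E)-enaminone F4. Cycloaddition of methanesulfonyl azide to the enamine double bond in MeCN at rt and fragmentation of the triazoline should release the N-sulfonylformamidine and the diazoketone, so that the fallback comes back to the route at 13.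

Third: step 6. Etherification may take place at the wrong ortho hydroxyl, which would lead to the 8-prenyl series, or the benzylic electrophile may alkylate the electron-rich ring at carbon. The fallback makes the regiochemistry independent of steric discrimination by attaching the benzyl group before the prenyl group. It sets out from 6 (and uses 5). Silylation of 6 with TBSCl and imidazole at the para hydroxyl gives the symmetrical 4-silyloxy-2,6-dihydroxyacetophenone F5. Mitsunobu etherification of F5 with 5 (PPh3, DIAD, THF) gives the mono-benzyl ether F6, in which the two ortho hydroxyls were equivalent. Pd(PPh3)4-catalysed O-allylation of the remaining phenol with tert-butyl 2-methylbut-3-en-2-yl carbonate in THF gives the 1,1-dimethylallyl aryl ether F7. Heating F7 in toluene at 110 °C should bring about an aromatic Claisen rearrangement to the only free ortho carbon, which delivers the prenyl group next to the liberated hydroxyl, and the fallback comes back to the route at 10.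

**Further compounds**

F1 | step 9 | 1-[6-{[3-(TBS-oxy)-4-methoxy-2-prenylphenyl]methoxy}-2,4-bis(TBS-oxy)-3-prenylphenyl]ethenyl acetate (enol acetate of 11) | C=C(OC(C)=O)c1c(OCc2ccc(OC)c(O[Si](C)(C)C(C)(C)C)c2CC=C(C)C)cc(O[Si](C)(C)C(C)(C)C)c(CC=C(C)C)c1O[Si](C)(C)C(C)(C)C
F2 | step 9 | racemic 5,7-bis(TBS-oxy)-2-[3-(TBS-oxy)-4-methoxy-2-prenylphenyl]-6-prenyl-2,3-dihydro-4H-chromen-4-one | COc1ccc(C2CC(=O)c3c(cc(O[Si](C)(C)C(C)(C)C)c(CC=C(C)C)c3O[Si](C)(C)C(C)(C)C)O2)c(CC=C(C)C)c1O[Si](C)(C)C(C)(C)C
F3 | step 9 | (2R)-5,7-bis(TBS-oxy)-2-[3-(TBS-oxy)-4-methoxy-2-prenylphenyl]-6-prenyl-2,3-dihydro-4H-chromen-4-one | COc1ccc([C@H]2CC(=O)c3c(cc(O[Si](C)(C)C(C)(C)C)c(CC=C(C)C)c3O[Si](C)(C)C(C)(C)C)O2)c(CC=C(C)C)c1O[Si](C)(C)C(C)(C)C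
F4 | step 8 | (E)-3-(dimethylamino)-1-[6-{[3-(TBS-oxy)-4-methoxy-2-prenylphenyl]methoxy}-2,4-bis(TBS-oxy)-3-prenylphenyl]prop-2-en-1-one | CN(C)/C=C/C(=O)c1c(OCc2ccc(OC)c(O[Si](C)(C)C(C)(C)C)c2CC=C(C)C)cc(O[Si](C)(C)C(C)(C)C)c(CC=C(C)C)c1O[Si](C)(C)C(C)(C)C
F5 | step 6 | 1-[4-(tert-butyldimethylsilyloxy)-2,6-dihydroxyphenyl]ethan-1-one | CC(=O)c1c(O)cc(O[Si](C)(C)C(C)(C)C)cc1O
F6 | step 6 | 1-[2-{[3-(TBS-oxy)-4-methoxy-2-prenylphenyl]methoxy}-4-(TBS-oxy)-6-hydroxyphenyl]ethan-1-one | CC(=O)c1c(O)cc(O[Si](C)(C)C(C)(C)C)cc1OCc1ccc(OC)c(O[Si](C)(C)C(C)(C)C)c1CC=C(C)C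
F7 | step 6 | 1-[2-{[3-(TBS-oxy)-4-methoxy-2-prenylphenyl]methoxy}-4-(TBS-oxy)-6-(2-methylbut-3-en-2-yloxy)phenyl]ethan-1-one | CC(=O)c1c(OC(C)(C)C=C)cc(O[Si](C)(C)C(C)(C)C)cc1OCc1ccc(OC)c(O[Si](C)(C)C(C)(C)C)c1CC=C(C)C
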